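**Retrosynthetic overview**
- Target ⇐ meso triol, by acetylation of the two secondary allylic hydroxyls only.
- Triol ⇐ 2-hydroxy-2-undecanoylcyclopent-4-ene-1,3-dione, by double 1,2-reduction of the ring ketones from the face anti to the acyl chain (sets all three stereocentres).
- Cyclopentenedione ⇐ 3-decyl-2-hydroxy-1,4-benzoquinone, by hydroxylation at the alkyl-bearing carbon and α-ketol (acyloin) ring contraction 6→5.
- Hydroxyquinone ⇐ 3-decylbenzene-1,2,4-triol ⇐ 1,2,4-trimethoxybenzene + 1-bromodecane (ortho-lithiation/alkylation, demethylation).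
- Ring order: the benzene ring of the starting material is the only carbocycle carried; the cyclopentene is made from it in one operation, and no other ring is formed.

Assumption: the SMILES describes a meso (achiral) compound, with both acetoxy groups cis to each other and to the undecanoyl group and the tertiary OH trans to both, so only relative configuration must be controlled; the presumed biosynthesis is taken as 3-alkylbenzene-1,2,4-triol → hydroxyquinone → C-hydroxylation → α-ketol ring contraction → ketone reduction → acetylation.

**Route**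

Step 1
Reactants: 1 1,2,4-trimethoxybenzene; 2 1-bromodecane
Product: 4 2-decyl-1,3,4-trimethoxybenzene, via (2,3,6-trimethoxyphenyl)lithium 3 (not isolated)
Conditions: n-BuLi (1.1 equiv), THF, 0 °C → rt, 1 h; then 2 (1.2 equiv), 0 → 50 °C
Reagents that add atoms: none
Why: Directed ortho-metalation removes the C-3 hydrogen flanked by two methoxy groups, and the aryllithium is alkylated by the primary bromide (SN2); no stereocentre.

Step 2
Reactants: 4 2-decyl-1,3,4-trimethoxybenzene
Product: 5 3-decylbenzene-1,2,4-triol
Conditions: BBr3 (4 equiv), CH2Cl2, −78 °C → rt; degassed H2O, under Ar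
Reagents that add atoms: none
Why: BBr3 ether cleavage removes all three aryl methyl groups, and the air-sensitive triol is kept under argon and used directly; no stereocentre.

Step 3
Reactants: 5 3-decylbenzene-1,2,4-triol
Product: 8 2-hydroxy-2-undecanoylcyclopent-4-ene-1,3-dione, via 3-decyl-2-hydroxy-1,4-benzoquinone 6 (not isolated), via 3-decyl-3-hydroxycyclohex-5-ene-1,2,4-trione 7 (not isolated)
Conditions: DMDO (2.2 equiv, acetone), CH2Cl2, 4 Å MS, −40 → 0 °C; concentrate; then Et3N (10 mol %), CH2Cl2, 0 °C → rt
Reagents that add atoms: dimethyldioxirane (DMDO), CC1(C)OO1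
Why: Proposed new method: the first equivalent of DMDO dehydrogenates the hydroquinone to hydroxyquinone 6, the second transfers oxygen to the nucleophilic enol carbon C-3 (as in the known dioxirane hydroxylation of 1,3-dicarbonyl enols) to give α-ketol 7, and base-catalysed α-ketol (acyloin) rearrangement shifts the C-4 acyl carbon from C-3 to C-2, contracting the ring to 8 with relief of the 1,2-dione repulsion; the closest known reactions are the humulone → isohumulone acyloin ring contraction and the hydroxylative ring contraction of 2-hydroxy-3-alkylquinones (Hooker oxidation), and 8 is achiral so no stereocentre is at stake.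

Step 4
Reactants: 8 2-hydroxy-2-undecanoylcyclopent-4-ene-1,3-dione
Product: 9 1-[(1r,2R,5S)-1,2,5-trihydroxycyclopent-3-en-1-yl]undecan-1-one
Conditions: NaBH4 (1.1 equiv), CeCl3·7H2O (2.2 equiv), MeOH–THF 1:1, −78 °C; AcOH quench at −78 °C
Reagents that add atoms: none
Why: In this Luche reduction the two conjugated enedione carbonyls should react faster than the α-quaternary dialkyl ketone, and each is attacked from the face carrying the small tertiary OH (anti to the undecanoyl chain), so both new hydroxyls end up cis to the acyl group and trans to the tertiary OH, which sets all three stereocentres of the meso triol.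

Step 5
Reactants: 9 1-[(1r,2R,5S)-1,2,5-trihydroxycyclopent-3-en-1-yl]undecan-1-one
Product: 10 1-[(1r,2R,5S)-2,5-diacetoxy-1-hydroxycyclopent-3-en-1-yl]undecan-1-one
Conditions: Ac2O (2.5 equiv), pyridine (4 equiv), DMAP (5 mol %), CH2Cl2, 0 °C
Reagents that add atoms: acetic anhydride, CC(=O)OC(C)=O
Why: DMAP-catalysed O-acylation acetylates the two secondary allylic alcohols and leaves the hindered tertiary α-ketol hydroxyl free, with no stereocentre touched under these mild conditions.

**Compound list**
1 | 1,2,4-trimethoxybenzene | COc1ccc(OC)c(OC)c1 | starting material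
2 | 1-bromodecane | CCCCCCCCCCBr | starting material
3 | (2,3,6-trimethoxyphenyl)lithium | [Li]c1c(OC)ccc(OC)c1OC | intermediate
4 | 2-decyl-1,3,4-trimethoxybenzene | CCCCCCCCCCc1c(OC)ccc(OC)c1OC | intermediate
5 | 3-decylbenzene-1,2,4-triol | CCCCCCCCCCc1c(O)ccc(O)c1O | intermediate
6 | 3-decyl-2-hydroxy-1,4-benzoquinone | CCCCCCCCCCC1=C(O)C(=O)C=CC1=O | intermediate
7 | 3-decyl-3-hydroxycyclohex-5-ene-1,2,4-trione (racemic) | CCCCCCCCCCC1(O)C(=O)C(=O)C=CC1=O | intermediate
8 | 2-hydroxy-2-undecanoylcyclopent-4-ene-1,3-dione (achiral) | CCCCCCCCCCC(=O)C1(O)C(=O)C=CC1=O | intermediate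
9 | 1-[(1r,2R,5S)-1,2,5-trihydroxycyclopent-3-en-1-yl]undecan-1-one (meso; secondary OH groups cis to each other and to the acyl group, trans to the tertiary OH) | CCCCCCCCCCC(=O)[C@@]1(O)[C@@H](O)C=C[C@H]1O | intermediate
10 | 1-[(1r,2R,5S)-2,5-diacetoxy-1-hydroxycyclopent-3-en-1-yl]undecan-1-one (meso; acetoxy groups cis to each other and to the acyl group, trans to the tertiary OH) | CCCCCCCCCCC(=O)[C@@]1(O)[C@@H](OC(C)=O)C=C[C@H]1OC(C)=O | target

**Step count and risks**
Total steps: 5. Longest linear sequence: 5 (1 → 4 → 5 → 8 → 9 → 10).

Risk 1, step 3 (oxidation/ring-contraction cascade). It may stall at 6, divert to benzilic-acid or decyl-shift products, or lose the acyl group from 8. The fallback sets out from 2 and comes back at 8. 1-Bromodecane 2 is alkynylated with lithium acetylide–ethylenediamine complex in DMSO to give dodec-1-yne F1. Ruthenium-catalysed Markovnikov addition of acetic acid ([RuCl2(p-cymene)]2, P(2-furyl)3, Na2CO3, toluene, 50 °C) gives dodec-1-en-2-yl acetate F2. Maleic anhydride and AlCl3 in 1,2-dichloroethane then C-acylate F2 and close the ring by intramolecular Claisen condensation with loss of the acetyl group, giving 2-undecanoylcyclopent-4-ene-1,3-dione F3. DMDO hydroxylation of its enol at C-2 gives 8, and the route resumes at step 4.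

Risk 2, step 4 (chemo- and face-selective double reduction). The side-chain ketone may be reduced as well, methanol may cleave the acyl group from 8, or hydride may enter from the acyl face. The fallback sets out from 8 and comes back at 10. Compound 8 is reduced exhaustively (NaBH4 in excess, CeCl3, MeOH, −78 → 0 °C) to 1-(1-hydroxyundecyl)cyclopent-3-ene-1,2,5-triol F4, with ring hydroxyls placed as in 9 and a mixture of C-1′ epimers. The two ring allylic hydroxyls, which should be less hindered than the side-chain carbinol, are acetylated (Ac2O 2.1 equiv, pyridine, −20 °C) to give 2-hydroxy-2-(1-hydroxyundecyl)cyclopent-4-ene-1,3-diyl diacetate F5. Dess–Martin oxidation of the remaining secondary alcohol restores the ketone and gives 10 directly. This fallback relies on the same facial preference as step 4.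

Risk 3, step 2 (triol 5). It oxidises in air and demethylation may be incomplete. The fallback sets out from 4 and comes back at 6. Compound 4 is oxidatively demethylated with ceric ammonium nitrate (MeCN–H2O, 0 °C) to 3-decyl-2-methoxy-1,4-benzoquinone F6. Its vinylogous ester is hydrolysed (2 M NaOH, MeOH, then dilute acid) to hydroxyquinone 6, now isolated. Compound 6 enters step 3 at the hydroxylation stage with 1.1 equiv DMDO.

**Further compounds**
F1 | step 3 | dodec-1-yne | CCCCCCCCCCC#C
F2 | step 3 | dodec-1-en-2-yl acetate | CCCCCCCCCCC(=C)OC(C)=O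
F3 | step 3 | 2-undecanoylcyclopent-4-ene-1,3-dione | CCCCCCCCCCC(=O)C1C(=O)C=CC1=O
F4 | step 4 | 1-(1-hydroxyundecyl)cyclopent-3-ene-1,2,5-triol (ring configuration as in 9, C-1′ epimers) | CCCCCCCCCCC(O)[C@@]1(O)[C@@H](O)C=C[C@H]1O
F5 | step 4 | 2-hydroxy-2-(1-hydroxyundecyl)cyclopent-4-ene-1,3-diyl diacetate (ring configuration as in 10, C-1′ epimers) | CCCCCCCCCCC(O)[C@@]1(O)[C@@H](OC(C)=O)C=C[C@H]1OC(C)=O
F6 | step 2 | 3-decyl-2-methoxy-1,4-benzoquinone | CCCCCCCCCCC1=C(OC)C(=O)C=CC1=O
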